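Assumption: 2,3-dibromo-4-methylthiophene is taken as a purchasable building block, every chiral intermediate is racemic because the target is achiral, and "safe" is read as chemically robust.

## Structural features

The target 11 is a single benzene ring with five contiguous substituents and one hydrogen. Numbered from the carbon bearing the CH2SO2CH3 chain (C1), the ring carries H at C2, hydroxyls at C3 and C4, and bromines at C5 and C6, so catechol, vicinal dibromide and benzylic sulfone follow one another without a gap. The target has no stereocentre; the only stereocentres in the plan are the two neighbouring, cis-related sp3 carbons C3 and C4 of a dihydro intermediate, and both vanish on aromatisation. The fragile groups are the free catechol (air-oxidised to the ortho-quinone once deprotonated), the two aryl C–Br bonds (lost under reducing, organometallic or low-valent-metal conditions) and the acidic CH2 between ring and sulfone. The real difficulty is regiochemical: the dibromide must sit between an oxygen and the side chain on a ring whose electrophilic substitution is steered by the two oxygens. The key step avoids this by building the ring. C5=C6–C1=C2 is a diene that already carries both bromines and the side chain in the right order and can be held s-cis as a 2,3-dibromo-4-substituted thiophene 1,1-dioxide, while C3–C4 with its two oxygens is a symmetric ene-diol unit in the form of a cyclic carbonate. Joining the two makes C2–C3 and C4–C5 and leaves only a dehydrogenation and a carbonate hydrolysis.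

## Logic of the disconnections

11 ⇒ 10. The two phenolic O–H bonds of 11 are traced back to the two aryl O–C(=O) bonds of the cyclic carbonate in 10. This keeps the oxidation-prone catechol masked until the last operation at no extra cost, since the carbonate carbon comes in with the ring-forming step. The forward step must be a hydrolysis mild enough to spare the C–Br bonds and must keep oxygen away from the catecholate.

10 ⇒ 9. The aromatic sextet of 10 is opened by returning two hydrogens to the oxygen-bearing carbons C3 and C4, which gives the cis-dihydro compound 9. The problem changes from substitution of an arene to construction of a cyclohexa-1,3-diene, which a cycloaddition can deliver with every substituent in place. The forward step must remove two hydrogens under neutral conditions. Acid would ionise an allylic C–O bond, and base could deprotonate the CH2 next to the sulfone and expel a carbonate oxygen in a vinylogous elimination; either way a monophenol would result.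

9 ⇒ 6 + 7 (through 8). In 9 the bonds C2–C3 and C4–C5 are cut together. Putting the sulfonyl bridge back across C2 and C5 gives the bicyclic adduct 8, and a retro-[4+2] then separates the four-carbon diene 6 from the two-carbon partner 7. A pentasubstituted six-membered ring is reduced to a trisubstituted five-membered heterocycle and a symmetric bulk chemical. Because 7 is symmetric, no regiochemical question arises, and the mapping (thiophene C5–H becomes ring C2, thiophene C2–Br becomes ring C5) leads to the correct isomer only. The demand on the forward step is chemoselectivity: cross-cycloaddition must outrun self-dimerisation of 6 and must not be followed by a second addition to 9.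

6 ⇒ 4 (through 5). The two S=O bonds on the ring sulfur are removed to give the aromatic thiophene 4. The ring sulfone is the reactive function and is best made immediately before use, whereas 4 is a stable compound on which the side chain can be completed. The forward step needs an oxidant strong enough for an electron-poor sulfur. It must pass quickly through the mono-oxide 5 and must work without base, because the CH2 flanked by two sulfonyl-bearing groups in 6 is acidic.

4 ⇒ 2 + 3. The CH2–S bond of the side chain is cut to give the electrophile 2 and the sulfur nucleophile 3. This has to precede the ring oxidation, because 3 would add in a conjugate sense to the ring sulfone of 6. The forward step requires S-alkylation, not O-alkylation, of the ambident nucleophile.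

2 ⇒ 1. The CH2–Br bond is cut back to the methyl group of 1. Compound 1 already holds both ring bromines in the correct relation to the carbon substituent, so no aromatic halogenation has to be controlled anywhere. The forward step must brominate the side chain by a radical path faster than the free ring position reacts by an ionic path, and must stop after one bromine.

## Other disconnections considered

Alternative 1: The cut removes the ring–CH2 bond (C1–C7) and the C6–Br bond together. It leads back to the aryne A3 (3-bromo-4,5-dimethoxybenzyne, triple bond between C1 and C6) and A2 (bromomethyl methyl sulfone). In the forward key step a fluoride source would release A3 from an ortho-silyl aryl triflate. Formal insertion of A3 into the C–Br bond of A2 would give A1 (2,3-dibromo-4,5-dimethoxybenzyl methyl sulfone), and a double O-demethylation would finish the synthesis.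
- In its favour: the step is convergent and makes a C–C and a C–Br bond on adjacent carbons at once. The inductive pull of the bromine at C5 should polarise the aryne so that carbon attacks C1 and charge develops at C6, which is the required orientation. The ring is aromatic throughout, so no dehydrogenation is needed; on this point it is better than the chosen plan.
- Against it: insertion of an aryne into the sp3 C–Br bond of an α-halo sulfone is not an established process. The plausible stepwise path (addition of the α-sulfonyl carbanion, then bromine transfer to the aryl anion) would compete with simple protonation, with bromine ending on the benzylic carbon, and with loss of bromide from C5 to generate a second aryne. The silyl triflate precursor is itself a pentasubstituted arene, so the regiochemical problem is only moved backwards, and two methyl ethers must be cleaved with a strong Lewis acid at the end.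
- Comparison: structurally both plans set the C5/C6/C1 pattern through a reactive intermediate and not by electrophilic substitution, and the regiocontrol from aryne polarisation is the equal of that from a symmetric dienophile. Mechanistically the chosen cycloaddition rests on a known reaction class, whereas the insertion would have to be invented. In step count, four or more steps to the aryne precursor plus insertion and demethylation give no saving over six.

Alternative 2: The cut is the C3–O bond, with the second oxygen introduced last. Phenol A6 (2,3-dibromo-4-(methylsulfonylmethyl)phenol) would be converted into the silanol A5 (di-tert-butyl[2,3-dibromo-4-(methylsulfonylmethyl)phenoxy]silanol). In the forward key step a divalent palladium carboxylate catalyst and a trivalent iodine diacetate oxidant would palladate the only ortho C–H (C3), pass through tetravalent palladium and close the five-membered ring to give A4 (4,5-dibromo-2,2-di-tert-butyl-6-(methylsulfonylmethyl)-1,3,2-benzodioxasilole). Fluoride would then release 11.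
- In its favour: silanol-directed ortho-oxygenation of phenols is a known reaction type. C5 is blocked by bromine, so site selectivity is unambiguous and the equal of the chosen plan. The ring stays aromatic and the catechol is unveiled by a non-oxidative desilylation, which is better than a dehydrogenation followed by hydrolysis.
- Against it: electrophilic palladation of a ring deactivated by two bromines should be slow. Any zerovalent palladium formed off-cycle could insert into the C–Br bonds. The bulky silanol sits next to the C5 bromine. A6 itself is hard to reach, because direct bromination of a para-substituted phenol goes to both ortho positions and not to the 2,3-pattern.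
- Comparison: structurally this plan leaves the hardest feature, the placement of the bromines, unsolved, whereas the chosen plan takes it from a purchasable heterocycle. Mechanistically both key steps are precedented. From A6 only three steps would be needed, fewer than the five that follow 4, but the steps to A6 would more than cancel this advantage.

Alternative 3: The cut removes both C–O bonds at C3 and C4. In the forward key step whole cells expressing toluene dioxygenase would add both oxygens cis across the C3–C4 edge of A7 (1,2-dibromo-3-(methylsulfonylmethyl)benzene) to give A8 ((1S,2S)-3,4-dibromo-5-(methylsulfonylmethyl)cyclohexa-3,5-diene-1,2-diol). A dehydrogenation would then give 11.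
- In its favour: A7 needs only a side-chain bromination and a sulfinate displacement on a dibromotoluene. Both oxygens arrive in one aqueous step without protecting groups. On paper the route has four steps, which is better step economy than the chosen plan.
- Against it: the enzyme pocket is suited to mono- and small disubstituted benzenes, and a 1,2,3-trisubstituted substrate with a polar sulfone is a poor fit. Three contiguous C–H positions leave two possible edges (C2–C3 or C3–C4), and benzylic hydroxylation is a known side path. The enantioselectivity, the main asset of the method, is wasted because both stereocentres are destroyed. A8 dehydrates to phenols with traces of acid.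
- Comparison: A8 is the free, single-enantiomer diol corresponding to 9, so both plans pass through the same kind of cis-dihydro intermediate and share the aromatisation problem; they are equal on that point. The chosen plan fixes the position of the oxygens by construction and not by enzyme preference, and its cyclic carbonate blocks dehydration. It is therefore longer but more predictable.

Key step: step 4

## Route

Step 1
Reactants: 1 2,3-dibromo-4-methylthiophene
Product: 2 2,3-dibromo-4-(bromomethyl)thiophene
Conditions: NBS (1.05 equiv), AIBN (cat.), PhCF3, 85 °C
Reagents that add atoms: N-bromosuccinimide, O=C1CCC(=O)N1Br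
Why: Wohl–Ziegler radical-chain bromination: a bromine atom abstracts hydrogen from the thenylic methyl and the thienyl-stabilised radical takes bromine from the low standing concentration of Br2. The two ring bromines deactivate the free ring carbon towards the competing ionic bromination, and a slight excess of NBS limits a second side-chain bromination.

Step 2
Reactants: 2 2,3-dibromo-4-(bromomethyl)thiophene; 3 sodium methanesulfinate
Product: 4 2,3-dibromo-4-(methylsulfonylmethyl)thiophene
Conditions: CH3SO2Na (1.3 equiv), DMF, rt to 50 °C
Reagents that add atoms: none
Why: SN2 displacement of a primary thenylic bromide by the soft sulfur of the ambident sulfinate in a polar aprotic solvent should give the sulfone and not the sulfinate ester. The aryl C–Br bonds are inert to this nucleophile.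

Step 3
Reactants: 4 2,3-dibromo-4-(methylsulfonylmethyl)thiophene
Product: 6 2,3-dibromo-4-(methylsulfonylmethyl)thiophene 1,1-dioxide, via thiophene 1-oxide 5 (not isolated)
Conditions: (CF3CO)2O, H2O2·urea, MeCN, 0 °C to rt; cold base-free work-up
Reagents that add atoms: trifluoroperacetic acid (formed in the flask from trifluoroacetic anhydride and urea–hydrogen peroxide), OOC(=O)C(F)(F)F
Why: Electrophilic oxygen transfer from CF3CO3H to sulfur is the standard S-oxidation for halogenated, electron-poor thiophenes. The first transfer breaks the aromatic sextet and is rate-limiting, so the non-aromatic S-oxide 5 should be oxidised again faster than it can dimerise. The side-chain sulfone is already fully oxidised, and the acidic medium keeps the CH2 of 6 protonated.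

Step 4
Reactants: 6 2,3-dibromo-4-(methylsulfonylmethyl)thiophene 1,1-dioxide; 7 vinylene carbonate
Product: 9 cis-4,5-dibromo-6-(methylsulfonylmethyl)-3a,7a-dihydro-1,3-benzodioxol-2-one (racemic), via bridged sulfone cycloadduct 8 (not isolated)
Conditions: 7 (6 equiv), BHT (cat.), PhCl, 120 °C, N2 (SO2 vented)
Reagents that add atoms: none
Why: The C2 and C5 termini of the s-cis-locked, electron-poor diene of 6 add suprafacially across the C=C of 7 in a concerted thermal [4π+2π] cycloaddition to give the 7-thiabicyclo[2.2.1]heptene dioxide 8, which at the same temperature expels SO2 in a retro-cheletropic step and leaves the cyclohexa-1,3-diene 9. The closest known reaction type is the Diels–Alder reaction of halogenated thiophene 1,1-dioxides with alkenes with spontaneous SO2 extrusion, and 7 is an established 2π partner for electron-poor halogenated dienes. The six-membered carbocycle is closed by an intermolecular two-bond annulation (target bonds C2–C3 and C4–C5 form in one step), not by a stepwise cyclisation, and the sulfonyl bridge is then excised. The two new stereocentres (C3a and C7a of 9) are set cis by suprafacial addition to the ring-locked Z alkene of 7, whose carbonate holds both oxygens on one face; the endo/exo question at 8 disappears when the bridgeheads return to sp2, and 9 is racemic, which is immaterial because both centres are erased in step 5. No regiochemistry arises because 7 is symmetric. The selectivity needed is chemoselectivity, cross-cycloaddition ahead of self-dimerisation of 6 and of a second addition of 7 to 9: the two bromines and the C4 substituent shield both C=C bonds of 6 as 2π components while lowering its LUMO, the excess of 7 raises the bimolecular rate, and 9 is a far less reactive, unstrained and hindered diene. The cyclic carbonate cannot reach the ring hydrogens for a syn-elimination, so 9 should survive the heating without collapsing to a phenol.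

Step 5
Reactants: 9 cis-4,5-dibromo-6-(methylsulfonylmethyl)-3a,7a-dihydro-1,3-benzodioxol-2-one
Product: 10 4,5-dibromo-6-(methylsulfonylmethyl)-1,3-benzodioxol-2-one
Conditions: DDQ (1.5 equiv), 1,4-dioxane, 90 °C
Reagents that add atoms: none
Why: DDQ dehydrogenation: hydride abstraction from an allylic, oxygen-bearing ring C–H gives a cyclohexadienyl cation that loses the neighbouring proton, with aromatisation as the driving force. The medium is neutral, so neither acid ionisation of a C–O bond nor base-induced vinylogous elimination through the side-chain CH2 can divert 9 to a monophenol. Both stereocentres are removed here.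

Step 6
Reactants: 10 4,5-dibromo-6-(methylsulfonylmethyl)-1,3-benzodioxol-2-one
Product: 11 3,4-dibromo-5-(methylsulfonylmethyl)benzene-1,2-diol (CNP0131477.0)
Conditions: NaHCO3 (aq, 2 equiv), THF, rt, argon; then 1 M HCl
Reagents that add atoms: none
Why: Hydrolysis of a strained, activated aryl cyclic carbonate by acyl–oxygen cleavage followed by decarboxylation of the aryl hydrogen carbonate; both ring oxygens stay on the arene. Bicarbonate is too weak to touch the sulfone CH2 or the C–Br bonds, and exclusion of air plus acidic work-up protects the catechol from quinone formation.

## Compound list

1 | 2,3-dibromo-4-methylthiophene | Cc1csc(Br)c1Br | starting material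
2 | 2,3-dibromo-4-(bromomethyl)thiophene | BrCc1csc(Br)c1Br | intermediate
3 | sodium methanesulfinate | CS(=O)[O-].[Na+] | starting material
4 | 2,3-dibromo-4-(methylsulfonylmethyl)thiophene | CS(=O)(=O)Cc1csc(Br)c1Br | intermediate
5 | 2,3-dibromo-4-(methylsulfonylmethyl)thiophene 1-oxide (not isolated; pyramidal sulfur, racemic and configurationally labile) | CS(=O)(=O)CC1=CS(=O)C(Br)=C1Br | intermediate
6 | 2,3-dibromo-4-(methylsulfonylmethyl)thiophene 1,1-dioxide | CS(=O)(=O)CC1=CS(=O)(=O)C(Br)=C1Br | intermediate
7 | vinylene carbonate (1,3-dioxol-2-one) | O=C1OC=CO1 | starting material
8 | endo-4,5-dibromo-6-(methylsulfonylmethyl)-3a,4,7,7a-tetrahydro-4,7-epithio-1,3-benzodioxol-2-one 8,8-dioxide (not isolated; racemic; drawn with the carbonate ring on the face away from the SO2 bridge, the exo isomer would converge to 9) | O=C1O[C@H]2[C@@H](O1)[C@@]3(Br)C(Br)=C(CS(C)(=O)=O)[C@@H]2S3(=O)=O | intermediate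
9 | cis-4,5-dibromo-6-(methylsulfonylmethyl)-3a,7a-dihydro-1,3-benzodioxol-2-one (racemic; the (3aR,7aR) enantiomer is drawn) | O=C1O[C@@H]2C=C(CS(C)(=O)=O)C(Br)=C(Br)[C@@H]2O1 | intermediate
10 | 4,5-dibromo-6-(methylsulfonylmethyl)-1,3-benzodioxol-2-one | O=C1Oc2cc(CS(C)(=O)=O)c(Br)c(Br)c2O1 | intermediate
11 | 3,4-dibromo-5-(methylsulfonylmethyl)benzene-1,2-diol (2,3-dibromo-4,5-dihydroxybenzyl methyl sulfone, CNP0131477.0; no stereocentre) | CS(=O)(=O)Cc1cc(O)c(O)c(Br)c1Br | target

## Step count and least certain steps

Total step count: 6. Longest linear sequence: 6 steps (1 → 2 → 4 → 6 → 9 → 10 → 11), with 3 and 7 entering as purchased reagents.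

Step 4 (key step). The most likely failure is loss of chemoselectivity: self-dimerisation or thermal decay of 6 outpaces the cross-cycloaddition, because 7 is only a modestly electron-rich 2π partner for an inverse-demand diene. A second cycloaddition of 7 onto 9 on prolonged heating is the next concern. The fallback sets out from 6 and comes back to the route at 11. The ene-diol is brought in as its much more electron-rich acetonide, 2,2-dimethyl-1,3-dioxole (CC1(C)OC=CO1), which should engage 6 at a lower temperature in a clearly inverse-demand pairing. The bridged adduct endo-4,5-dibromo-2,2-dimethyl-6-(methylsulfonylmethyl)-3a,4,7,7a-tetrahydro-4,7-epithio-1,3-benzodioxole 8,8-dioxide F1 would lose SO2 to give cis-4,5-dibromo-2,2-dimethyl-6-(methylsulfonylmethyl)-3a,7a-dihydro-1,3-benzodioxole F2. DDQ under neutral conditions would aromatise this to 4,5-dibromo-2,2-dimethyl-6-(methylsulfonylmethyl)-1,3-benzodioxole F3, and hot aqueous trifluoroacetic acid would remove the acetonide to give 11.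

Step 3. The likely failures are incomplete oxygen transfer to a sulfur deactivated by two bromines and a sulfonylmethyl group, dimerisation of 5 before its second oxidation, and self-condensation of 6 through its acidic CH2 during isolation. The fallback sets out from 1 and comes back to the route at 10; it oxidises the ring before the side chain is functionalised, so the substrate is less deactivated and has no acidic methylene.
- The same peracid would take 1 through 2,3-dibromo-4-methylthiophene 1-oxide F4 to 2,3-dibromo-4-methylthiophene 1,1-dioxide F5.
- Cycloaddition with 7 through the bridged adduct endo-4,5-dibromo-6-methyl-3a,4,7,7a-tetrahydro-4,7-epithio-1,3-benzodioxol-2-one 8,8-dioxide F6 would give cis-4,5-dibromo-6-methyl-3a,7a-dihydro-1,3-benzodioxol-2-one F7.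
- DDQ would give 4,5-dibromo-6-methyl-1,3-benzodioxol-2-one F8.
- Wohl–Ziegler bromination of the now benzylic methyl would give 4,5-dibromo-6-(bromomethyl)-1,3-benzodioxol-2-one F9.
- Displacement with 3 in dry DMF would deliver 10.

Step 5. The likely failure is sluggish hydride abstraction from a diene carrying two bromines, two acyloxy-bearing carbons and an electron-withdrawing side chain. Prolonged heating would then allow slow loss of one C–O bond and formation of a monophenol. The fallback sets out from 9 and comes back to the route at 11; it replaces C–H dehydrogenation by alcohol oxidation. Brief treatment of 9 with cold aqueous NaOH in THF should give racemic cis-3,4-dibromo-5-(methylsulfonylmethyl)cyclohexa-3,5-diene-1,2-diol F10; attack at the carbonate carbonyl is expected to be faster than deprotonation of the side-chain CH2, and acid is avoided throughout. One equivalent of Dess–Martin periodinane buffered with NaHCO3 would oxidise one allylic carbinol to 4,5-dibromo-6-hydroxy-3-(methylsulfonylmethyl)cyclohexa-2,4-dien-1-one F11 (or its regioisomer from the other carbinol). This is the keto tautomer of 11 and should enolise at once.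

Step 1. The likely failure is over-bromination of the side chain to a gem-dibromide alongside unreacted 1, with some ionic bromination at the free ring carbon if HBr and Br2 build up. The fallback sets out from 1 and comes back to the route at 2; it overshoots on purpose and reduces back. Excess NBS would brominate the side chain exhaustively to 2,3-dibromo-4-(dibromomethyl)thiophene F12. Diethyl phosphite with iPr2NEt in THF would then remove one bromine selectively to give 2.

## Further compounds

F1 | step 4 | endo-4,5-dibromo-2,2-dimethyl-6-(methylsulfonylmethyl)-3a,4,7,7a-tetrahydro-4,7-epithio-1,3-benzodioxole 8,8-dioxide (racemic, not isolated) | CC1(C)O[C@H]2[C@@H](O1)[C@@]3(Br)C(Br)=C(CS(C)(=O)=O)[C@@H]2S3(=O)=O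
F2 | step 4 | cis-4,5-dibromo-2,2-dimethyl-6-(methylsulfonylmethyl)-3a,7a-dihydro-1,3-benzodioxole (racemic) | CC1(C)O[C@@H]2C=C(CS(C)(=O)=O)C(Br)=C(Br)[C@@H]2O1
F3 | step 4 | 4,5-dibromo-2,2-dimethyl-6-(methylsulfonylmethyl)-1,3-benzodioxole | CC1(C)Oc2cc(CS(C)(=O)=O)c(Br)c(Br)c2O1
F4 | step 3 | 2,3-dibromo-4-methylthiophene 1-oxide (not isolated) | CC1=CS(=O)C(Br)=C1Br
F5 | step 3 | 2,3-dibromo-4-methylthiophene 1,1-dioxide | CC1=CS(=O)(=O)C(Br)=C1Br
F6 | step 3 | endo-4,5-dibromo-6-methyl-3a,4,7,7a-tetrahydro-4,7-epithio-1,3-benzodioxol-2-one 8,8-dioxide (racemic, not isolated) | O=C1O[C@H]2[C@@H](O1)[C@@]3(Br)C(Br)=C(C)[C@@H]2S3(=O)=O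
F7 | step 3 | cis-4,5-dibromo-6-methyl-3a,7a-dihydro-1,3-benzodioxol-2-one (racemic) | O=C1O[C@@H]2C=C(C)C(Br)=C(Br)[C@@H]2O1
F8 | step 3 | 4,5-dibromo-6-methyl-1,3-benzodioxol-2-one | O=C1Oc2cc(C)c(Br)c(Br)c2O1
F9 | step 3 | 4,5-dibromo-6-(bromomethyl)-1,3-benzodioxol-2-one | O=C1Oc2cc(CBr)c(Br)c(Br)c2O1
F10 | step 5 | cis-3,4-dibromo-5-(methylsulfonylmethyl)cyclohexa-3,5-diene-1,2-diol (racemic; the (1R,2R) enantiomer is drawn) | O[C@@H]1C=C(CS(C)(=O)=O)C(Br)=C(Br)[C@@H]1O
F11 | step 5 | 4,5-dibromo-6-hydroxy-3-(methylsulfonylmethyl)cyclohexa-2,4-dien-1-one (racemic, not isolated) | O=C1C=C(CS(C)(=O)=O)C(Br)=C(Br)[C@@H]1O
F12 | step 1 | 2,3-dibromo-4-(dibromomethyl)thiophene | BrC(Br)c1csc(Br)c1Br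
A1 | alternative 1 | 2,3-dibromo-4,5-dimethoxybenzyl methyl sulfone | COc1cc(CS(C)(=O)=O)c(Br)c(Br)c1OC
A2 | alternative 1 | bromomethyl methyl sulfone | CS(=O)(=O)CBr
A3 | alternative 1 | 3-bromo-4,5-dimethoxybenzyne | COC1=CC#CC(Br)=C1OC
A4 | alternative 2 | 4,5-dibromo-2,2-di-tert-butyl-6-(methylsulfonylmethyl)-1,3,2-benzodioxasilole | CC(C)(C)[Si]1(Oc2cc(CS(C)(=O)=O)c(Br)c(Br)c2O1)C(C)(C)C
A5 | alternative 2 | di-tert-butyl[2,3-dibromo-4-(methylsulfonylmethyl)phenoxy]silanol | CC(C)(C)[Si](O)(Oc1ccc(CS(C)(=O)=O)c(Br)c1Br)C(C)(C)C
A6 | alternative 2 | 2,3-dibromo-4-(methylsulfonylmethyl)phenol | CS(=O)(=O)Cc1ccc(O)c(Br)c1Br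
A7 | alternative 3 | 1,2-dibromo-3-(methylsulfonylmethyl)benzene | CS(=O)(=O)Cc1cccc(Br)c1Br
A8 | alternative 3 | (1S,2S)-3,4-dibromo-5-(methylsulfonylmethyl)cyclohexa-3,5-diene-1,2-diol | CS(=O)(=O)CC1=C[C@H](O)[C@H](O)C(Br)=C1Br
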